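**Assumptions:** The target SMILES has no stereocentre or stereogenic axis. Agecorynin F (5-hydroxy-6,7,2',3',4',5'-hexamethoxyflavone, C21H22O9) is achiral, so the "single enantiomer" requirement does not apply. Compounds 1 and 3 are taken to be catalogue chemicals.

## Retrosynthetic overview
1. 5-OH ⇐ chelation-directed mono-O-demethylation of the peri (C5) methyl ether of 5,6,7,2',3',4',5'-heptamethoxyflavone.
2. Ring C (O1–C2 bond and C2=C3) ⇐ oxidative cyclisation of a 2'-hydroxychalcone.
3. Chalcone Cα=Cβ ⇐ Claisen–Schmidt condensation of 2'-hydroxy-4',5',6'-trimethoxyacetophenone (ring A) with 2,3,4,5-tetramethoxybenzaldehyde (ring B).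
4. Aldehyde ⇐ formylation of symmetric 1,2,3,4-tetramethoxybenzene, which has only one type of Ar–H.
5. Ring order: rings A and B are bought as intact arenes, and the pyranone ring C is the only ring formed (step 3).

## Route

**Step 1**
Reactants: 1, 1,2,3,4-tetramethoxybenzene
Product: 2, 2,3,4,5-tetramethoxybenzaldehyde
Conditions: POCl3 (1.5 equiv), DMF, 0 → 80 °C, 4–6 h; then aq NaOAc
Reagents that add atoms: DMF, CN(C)C=O (formyl C–H); water, O (carbonyl O, from iminium hydrolysis)
Why: In this Vilsmeier–Haack formylation the two free positions (C5 and C6) are symmetry-equivalent and each lies ortho/para to OMe groups, so one regioisomer forms, and the new CHO deactivates the ring against a second formylation while the methyl ethers are untouched.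

**Step 2**
Reactants: 2, 2,3,4,5-tetramethoxybenzaldehyde; 3, 1-(6-hydroxy-2,3,4-trimethoxyphenyl)ethan-1-one (2'-hydroxy-4',5',6'-trimethoxyacetophenone)
Product: 4, (E)-1-(6-hydroxy-2,3,4-trimethoxyphenyl)-3-(2,3,4,5-tetramethoxyphenyl)prop-2-en-1-one (2'-hydroxy-2,3,4,5,4',5',6'-heptamethoxychalcone)
Conditions: 50% aq KOH (about 10 equiv), EtOH, rt, 24–48 h; then cold 1 M HCl to pH 3–4
Reagents that add atoms: none (both partners are numbered reactants; H2O is lost)
Why: In this Claisen–Schmidt aldol condensation the aldehyde cannot enolise, E1cB dehydration gives the thermodynamic E-enone (a geometry erased in step 3), and any flavanone formed by adventitious oxa-Michael closure converges on the same product in step 3.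

**Step 3**
Reactants: 4, the heptamethoxy-2'-hydroxychalcone
Product: 5, 5,6,7-trimethoxy-2-(2,3,4,5-tetramethoxyphenyl)-4H-chromen-4-one (5,6,7,2',3',4',5'-heptamethoxyflavone)
Conditions: I2 (10 mol %), DMSO, 130 °C, 2–3 h; then aq Na2S2O3
Reagents that add atoms: none (net loss of 2 H)
Why: In this I2/DMSO oxidative cyclisation the only free phenol closes by 6-endo oxa-Michael addition and α-iodination/HI elimination installs C2=C3, with DMSO reoxidising HI so that the low iodine loading limits ring iodination, and no stereocentre persists.

**Step 4**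
Reactants: 5, 5,6,7,2',3',4',5'-heptamethoxyflavone
Product: 6, agecorynin F (5-hydroxy-6,7-dimethoxy-2-(2,3,4,5-tetramethoxyphenyl)-4H-chromen-4-one)
Conditions: BCl3 (1.0 M in CH2Cl2, 1.5 equiv), CH2Cl2, −78 → 0 °C, 1–2 h, TLC control; then MeOH/1 M HCl
Reagents that add atoms: none (CH3 is replaced by H on work-up)
Why: In this chelation-controlled Lewis-acid ether cleavage BCl3 bridges the C4 carbonyl and the peri 5-OMe, so chloride removes only that methyl through a six-membered borate chelate, while the other six OMe groups lack this activation and survive at low temperature without acid-induced Wessely–Moser ring opening.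

## Compound list
1 | 1,2,3,4-tetramethoxybenzene | COc1ccc(OC)c(OC)c1OC | starting material
2 | 2,3,4,5-tetramethoxybenzaldehyde | O=Cc1cc(OC)c(OC)c(OC)c1OC | intermediate
3 | 1-(6-hydroxy-2,3,4-trimethoxyphenyl)ethan-1-one | CC(=O)c1c(O)cc(OC)c(OC)c1OC | starting material
4 | (E)-2'-hydroxy-2,3,4,5,4',5',6'-heptamethoxychalcone | COc1cc(/C=C/C(=O)c2c(O)cc(OC)c(OC)c2OC)c(OC)c(OC)c1OC | intermediate
5 | 5,6,7,2',3',4',5'-heptamethoxyflavone | COc1cc(-c2cc(=O)c3c(OC)c(OC)c(OC)cc3o2)c(OC)c(OC)c1OC | intermediate
6 | agecorynin F (achiral) | COc1cc(-c2cc(=O)c3c(O)c(OC)c(OC)cc3o2)c(OC)c(OC)c1OC | target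

## Summary
Total step count: 4
Longest linear sequence: 4 (1 → 2 → 4 → 5 → 6)

**Steps most likely to fail, with fallbacks**
1. **Step 4.**
   - Risk: further cleavage at 6-OMe, or at the crowded 3'/4'-OMe groups.
   - Fallback: stop aiming for mono-cleavage. Drive the A ring to the 5,6-diol (AlBr3/MeCN), then re-methylate only the 6-OH (Me2SO4 1 equiv, K2CO3, acetone). The chelated 5-OH is inert under these conditions. This sequence also recycles any over-demethylated by-product from the BCl3 reaction.
2. **Step 3.**
   - Risk: iodination at C8 or C3 of the very electron-rich system, or incomplete oxidation.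
   - Fallback: use a redox-neutral Baker–Venkataraman route. Pinnick oxidation of 2 gives the acid, and (COCl)2 gives the acid chloride. O-Aroylation of 3 followed by KOH/pyridine acyl migration gives the 1,3-diketone, and H2SO4/AcOH cyclodehydration gives 5.
3. **Step 2.**
   - Risk: a sluggish aldol between the di-ortho-substituted ketone and the electron-rich, ortho-substituted aldehyde, with competing Cannizzaro reaction.
   - Fallback: build ring C by Pd-catalysed carbonylative annulation. Convert 2 to 1-ethynyl-2,3,4,5-tetramethoxybenzene (Ohira–Bestmann). Couple it with 2-iodo-3,4,5-trimethoxyphenol (NIS on 3,4,5-trimethoxyphenol) under CO with PdCl2(PPh3)2 and Et2NH. This gives 5 directly through the ynone.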